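- If X is the reagent that gets used up, the question for each flask is how much Q one X makes, and the plateaus of the earlier runs can be read for that.

| flask | Z | X | remark | time |
|---|---|---|---|---|
| Wednesday's | 0.10 M | 0.080 M | run made earlier |  |
| Saturday's | 0.050 M | 0.080 M | run made earlier |  |
| Tuesday's | 0.20 M | 0.080 M | run made earlier |  |
| Monday's | 0.10 M | 0.16 M | run made earlier |  |
| birch | 0.10 M | 0.0800 M (fed, over 5.0 d) | all else is in the flask from the start; the feed brings no volume worth counting | 12 d |
| larch | 0.10 M | 0.0800 M | everything together at the start | 12 d |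
| elm | 0.10 M (fed, over 5.0 d) | 0.0800 M | all else is in the flask from the start; the feed brings no volume worth counting | 12 d |

| run | time / d | Q / % |
|---|---|---|
| Wednesday's | 1.04 | 45 |
| Wednesday's | 1.67 | 50 |
| Wednesday's | 2.50 | 50 |
| Wednesday's | 4.00 | 47 |
| Wednesday's | 8.00 | 50 |
| Wednesday's | 12.0 | 48 |
| Saturday's | 1.67 | 63 |
| Saturday's | 3.00 | 60 |
| Saturday's | 5.00 | 61 |
| Saturday's | 6.00 | 58 |
| Saturday's | 8.00 | 59 |
| Saturday's | 10.0 | 58 |
| Tuesday's | 1.67 | 28 |
| Tuesday's | 3.00 | 25 |
| Tuesday's | 5.00 | 27 |
| Tuesday's | 6.00 | 27 |
| Tuesday's | 8.00 | 26 |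
| Tuesday's | 10.0 | 26 |
| Monday's | 2.08 | 60 |
| Monday's | 4.00 | 56 |
| Monday's | 6.00 | 58 |
| Monday's | 8.00 | 60 |
| Monday's | 10.0 | 59 |

(each reading ± 1.5 percentage points)

- the analysis behind the earlier runs scatters by 1.5 percentage points, standard deviation

- the best flask by amount of Q, in percent of the Z charged; "all alike" if 1.5 percentage points covers them all (birch / larch / elm / all alike)
- amount of Q at the end, in percent of the Z charged, birch
- amount of Q at the end, in percent of the Z charged, larch
- amount of Q at the end, in percent of the Z charged, elm

- Let r be X charged over Z charged. Saturday and Monday share r = 1.60 and level off alike, near 61% and 58%, so in these runs the plateau follows r.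
- At the low end, Tuesday (r = 0.400) averages 26.5%, which makes 0.663 Q per X charged: the X yield y, a yield on the limiting reagent.
- At the high end, Monday's average gives 0.366 Q per X.
- Joining the ends: Wednesday (r = 0.800) averages 48.3%, less than the 53.0% that y predicts. Larch repeats Wednesday, so this reckoning takes 48.3% for larch.
- Birch drips X into Z, the low-r end, so y times r gives 53.0%. Elm drips Z into X, the high-r end, so Monday's yield gives 29.3%, probably less.
- The weak link is y itself, since Tuesday's r is not zero. Wednesday's yield of 0.604 is lower, and extending that trend gives 57.7% for birch. That extension is for r near zero, and r in birch grows as the feed runs; this reckoning commits to the lower 53.0%.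
- The forecast differs: all alike, with birch 49%, larch 49%, elm 49%, holding that “each run seems to have stopped at a balance rather than because something ran out”.
- The flasks give birch 52.4%, larch 48.3%, elm 18.9%; the best is birch.

    Z + X → D + Q (k = 0.0990 /M/min)
    Q + X → D + G (k = 0.00440 /M/min)
    G + X → D + L (k = 0.00450 /M/min)
    Q ⇌ E (K = 0.430, k = 0.00130 /min)
    2 X → J (k = 0.00870 /M/min)

- Elm falls below even this reckoning's 29.3%; it ends with X at 0% and J at 0.0245 M, which holds 61.2% of the X charged, while birch holds J at 2.73 × 10⁻⁴ M. Birch's result means 0.656 Q per X, beside y = 0.663.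
- A neighbouring flask is birch with 0.020 M of X, so r = 0.200, and y predicts 13.2%. It gives 13.9%.

(All runs were generated by integration on assumed constants; noise was put on by code.)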